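**Strategy.** The chromanone ring C is disconnected at C3–C4 and O1–C2. Ring A is a salicylaldehyde already carrying the C8 side chain, whose only free phenol is the future O1. With trimethyl orthoformate and a chiral Brønsted acid it becomes a 4-methoxy ortho-quinone methide (oxocarbenium), the heterodiene O1=C8a–C4a=C4. An inverse-demand oxa-[4+2] with the ring B styrene (C2=C3) forges both bonds and the C2 stereocentre in one operation; the C4 methoxy group is a latent ketone. The side-chain stereocentres come from (R)-β-methyl-γ-butyrolactone and an Evans prenylation, and the chain is joined to ring A by Negishi coupling.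

Key step: step 11

Remark: (R)-4-methyldihydrofuran-2(3H)-one is taken as a catalogue chiral building block, and the antipode of the chiral acid that leads to the 2S series in step 11 is to be fixed in a first small run.

**Step 1**
Reactants: 1 (R)-4-methyldihydrofuran-2(3H)-one
Product: 4 (R)-4-[(tert-butyldiphenylsilyl)oxy]-3-methylbutanoic acid, via potassium hydroxy-carboxylate 2 (not isolated), via bis-silylated ester 3 (not isolated)
Conditions: KOH, MeOH/H2O, rt, then evaporation; TBDPSCl, imidazole, DMF, rt; K2CO3, MeOH/THF/H2O, rt, then pH 4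
Reagents that add atoms: potassium hydroxide [K+].[OH-]; tert-butyl(chloro)diphenylsilane CC(C)(C)[Si](Cl)(c1ccccc1)c1ccccc1
Why: Lactone saponification, exhaustive silylation and selective cleavage of the labile silyl ester is the standard entry to a 4-silyloxy acid, and the methyl-bearing stereocentre is not touched.

**Step 2**
Reactants: 4 (R)-4-[(tert-butyldiphenylsilyl)oxy]-3-methylbutanoic acid; 5 (S)-4-benzyloxazolidin-2-one
Product: 8 (S)-4-benzyl-3-[(R)-4-[(tert-butyldiphenylsilyl)oxy]-3-methylbutanoyl]oxazolidin-2-one, via mixed pivalic anhydride 6 (not isolated), via lithiated oxazolidinone 7 (not isolated)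
Conditions: 4, Et3N, PivCl, THF, −20 °C; 5, n-BuLi, THF, −78 °C; combined, −78 to 0 °C
Reagents that add atoms: none
Why: N-Acylation of the lithiated Evans oxazolidinone by the mixed pivalic anhydride should occur at the less hindered acyl group without affecting any stereocentre.

**Step 3**
Reactants: 8 (S)-4-benzyl-3-[(R)-4-[(tert-butyldiphenylsilyl)oxy]-3-methylbutanoyl]oxazolidin-2-one
Product: 10 (S)-4-benzyl-3-[(2S,3R)-4-[(tert-butyldiphenylsilyl)oxy]-3-methyl-2-(3-methylbut-2-en-1-yl)butanoyl]oxazolidin-2-one, via sodium (Z)-enolate 9 (not isolated)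
Conditions: NaN(SiMe3)2, THF, −78 °C; prenyl bromide, −78 to −45 °C
Reagents that add atoms: 1-bromo-3-methylbut-2-ene CC(C)=CCBr
Why: Evans asymmetric alkylation, in which the chelated (Z)-enolate is prenylated on the face opposite the benzyl group of the (S)-auxiliary, should set the new stereocentre (2S in the imide, the later R centre next to the benzylic CH2) under auxiliary control over the neighbouring methyl centre.

**Step 4**
Reactants: 10 (S)-4-benzyl-3-[(2S,3R)-4-[(tert-butyldiphenylsilyl)oxy]-3-methyl-2-(3-methylbut-2-en-1-yl)butanoyl]oxazolidin-2-one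
Product: 11 (2S,3R)-4-[(tert-butyldiphenylsilyl)oxy]-3-methyl-2-(3-methylbut-2-en-1-yl)butan-1-ol
Conditions: LiBH4, MeOH (1 equiv), Et2O, 0 °C
Reagents that add atoms: none
Why: Reductive cleavage of the N-acyl oxazolidinone with LiBH4 should give the primary alcohol without epimerisation and return the auxiliary.

**Step 5**
Reactants: 11 (2S,3R)-4-[(tert-butyldiphenylsilyl)oxy]-3-methyl-2-(3-methylbut-2-en-1-yl)butan-1-ol
Product: 12 tert-butyl{[(2R,3S)-3-(iodomethyl)-2,6-dimethylhept-5-en-1-yl]oxy}diphenylsilane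
Conditions: I2, PPh3, imidazole, CH2Cl2, 0 °C to rt
Reagents that add atoms: iodine II
Why: Appel-type iodination of the primary alcohol proceeds at the CH2 carbon only, so both stereocentres are retained.

**Step 6**
Reactants: 13 2,4,6-trihydroxybenzaldehyde
Product: 14 2,4-bis[(tert-butyldimethylsilyl)oxy]-6-hydroxybenzaldehyde
Conditions: TBSCl (2.1 equiv), i-Pr2NEt, THF/DMF, 0 °C
Reagents that add atoms: tert-butyl(chloro)dimethylsilane CC(C)(C)[Si](C)(C)Cl
Why: The para hydroxyl and one ortho hydroxyl should be silylated while the last ortho hydroxyl stays hydrogen-bonded to the aldehyde, the usual selectivity of phloroglucinaldehyde.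

**Step 7**
Reactants: 14 2,4-bis[(tert-butyldimethylsilyl)oxy]-6-hydroxybenzaldehyde
Product: 15 4,6-bis[(tert-butyldimethylsilyl)oxy]-2-hydroxy-3-iodobenzaldehyde
Conditions: NIS, CH2Cl2, 0 °C, dark
Reagents that add atoms: N-iodosuccinimide O=C1CCC(=O)N1I
Why: Electrophilic aromatic iodination is expected ortho to the free phenol, at the position flanked by OH and one silyloxy group, not at the position shielded by two bulky silyloxy groups.

**Step 8**
Reactants: 12 tert-butyl{[(2R,3S)-3-(iodomethyl)-2,6-dimethylhept-5-en-1-yl]oxy}diphenylsilane; 15 4,6-bis[(tert-butyldimethylsilyl)oxy]-2-hydroxy-3-iodobenzaldehyde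
Product: 17 4,6-bis[(tert-butyldimethylsilyl)oxy]-3-[(2R,3R)-4-[(tert-butyldiphenylsilyl)oxy]-3-methyl-2-(3-methylbut-2-en-1-yl)butyl]-2-hydroxybenzaldehyde, via alkylzinc iodide 16 (not isolated)
Conditions: 12, Zn dust, LiCl, THF, 40 °C; then slow addition to 15, Pd(OAc)2 (5 mol%), SPhos (10 mol%), THF, 25 to 40 °C
Reagents that add atoms: none
Why: Negishi cross-coupling of the primary alkylzinc iodide with the aryl iodide under Pd(OAc)2/SPhos, a system that tolerates free phenols and aldehydes when the zinc reagent is added slowly, joins the chain to ring A without touching a stereocentre.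

**Step 9**
Reactants: 18 4-hydroxy-2-methoxybenzaldehyde
Product: 19 4-[(tert-butyldimethylsilyl)oxy]-2-methoxybenzaldehyde
Conditions: TBSCl, imidazole, CH2Cl2, rt
Reagents that add atoms: tert-butyl(chloro)dimethylsilane CC(C)(C)[Si](C)(C)Cl
Why: Standard silylation of the phenol.

**Step 10**
Reactants: 19 4-[(tert-butyldimethylsilyl)oxy]-2-methoxybenzaldehyde
Product: 20 tert-butyl(4-ethenyl-3-methoxyphenoxy)dimethylsilane
Conditions: Ph3PCH3Br, NaN(SiMe3)2, THF, 0 °C; then 19, 0 °C to rt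
Reagents that add atoms: methyltriphenylphosphonium bromide C[P+](c1ccccc1)(c1ccccc1)c1ccccc1.[Br-]
Why: Wittig methylenation of the aryl aldehyde gives the electron-rich styrene under non-acidic conditions that keep the aryl silyl ether.

**Step 11**
Reactants: 17 4,6-bis[(tert-butyldimethylsilyl)oxy]-3-[(2R,3R)-4-[(tert-butyldiphenylsilyl)oxy]-3-methyl-2-(3-methylbut-2-en-1-yl)butyl]-2-hydroxybenzaldehyde; 20 tert-butyl(4-ethenyl-3-methoxyphenoxy)dimethylsilane
Product: 23 (2S,4S)-5,7-bis[(tert-butyldimethylsilyl)oxy]-2-{4-[(tert-butyldimethylsilyl)oxy]-2-methoxyphenyl}-8-[(2R,3R)-4-[(tert-butyldiphenylsilyl)oxy]-3-methyl-2-(3-methylbut-2-en-1-yl)butyl]-4-methoxychromane, via dimethyl acetal 21 (not isolated), via oxocarbenium ion 22 (not isolated)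
Conditions: HC(OMe)3 (1.5 equiv), 3,3'-bis(2,4,6-triisopropylphenyl)-BINOL N-triflylphosphoramide (10 mol%), 4 Å MS, CH2Cl2, 0 °C; then 20 (2 equiv, slow addition), −60 to −40 °C
Reagents that add atoms: trimethyl orthoformate COC(OC)OC
Why: Proposed new method: acid-catalysed acetalisation of 17 and ionisation of 21 should give the 4-methoxy ortho-quinone methide in its O-protonated form (oxocarbenium 22) as a contact ion pair with the chiral phosphoramidate, and styrene 20 then adds in an inverse-electron-demand oxa-[4+2] in which its CH2 terminus bonds to the carbenium carbon (C3–C4) and the phenolic oxygen captures the developing benzylic cation (O1–C2), asynchronously but in one operation. The closest known reaction types are the racemic acid-catalysed three-component coupling of salicylaldehydes, orthoformates and styrenes to 4-alkoxychromans and the chiral Brønsted acid-catalysed [4+2] cycloadditions of ortho-quinone methides with styrenes and of salicylaldehyde-acetal oxocarbenium ions with vinyl ethers; new here is the enantioselective pairing of the 4-alkoxy heterodiene with a styrene. The dihydropyran ring C is closed in the [4+2] mode (4π heterodiene O1=C8a–C4a=C4 plus the 2π unit C2=C3), which in the stepwise limit is a six-membered closure of the phenol oxygen onto the benzylic cation. C2 (S) is to be set by the chiral counter-anion, hydrogen-bonded to the phenol and shielding one face of the planar heterodiene, while C4 follows from the endo approach of the aryl group (2,4-cis) and is erased in step 12. The step needs regioselectivity (secured by the polarisation of the styrene by its ortho-methoxy and para-silyloxy groups and by the fact that the only free phenol of 17 is the one next to the side chain), chemoselectivity for the styrene over the trisubstituted side-chain alkene (secured by the much higher nucleophilicity of the styrene) and facial selectivity (catalyst control, the side-chain stereocentres being remote).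

**Step 12**
Reactants: 23 (2S,4S)-5,7-bis[(tert-butyldimethylsilyl)oxy]-2-{4-[(tert-butyldimethylsilyl)oxy]-2-methoxyphenyl}-8-[(2R,3R)-4-[(tert-butyldiphenylsilyl)oxy]-3-methyl-2-(3-methylbut-2-en-1-yl)butyl]-4-methoxychromane
Product: 24 (2S)-5,7-bis[(tert-butyldimethylsilyl)oxy]-2-{4-[(tert-butyldimethylsilyl)oxy]-2-methoxyphenyl}-8-[(2R,3R)-4-[(tert-butyldiphenylsilyl)oxy]-3-methyl-2-(3-methylbut-2-en-1-yl)butyl]chroman-4-one
Conditions: DDQ, CH2Cl2/pH 7 buffer, 0 °C to rt
Reagents that add atoms: water O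
Why: DDQ oxidation of a benzylic methyl ether, in which hydride abstraction should occur at C4 (benzylic to the trioxygenated ring A and alpha to the methoxy group) and water converts the oxocarbenium ion into the ketone, leaves C2 untouched.

**Step 13**
Reactants: 24 (2S)-5,7-bis[(tert-butyldimethylsilyl)oxy]-2-{4-[(tert-butyldimethylsilyl)oxy]-2-methoxyphenyl}-8-[(2R,3R)-4-[(tert-butyldiphenylsilyl)oxy]-3-methyl-2-(3-methylbut-2-en-1-yl)butyl]chroman-4-one
Product: 25 (2S)-5,7-dihydroxy-2-(4-hydroxy-2-methoxyphenyl)-8-[(2R,3R)-4-hydroxy-3-methyl-2-(3-methylbut-2-en-1-yl)butyl]chroman-4-one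
Conditions: Bu4NF/AcOH (1:1, excess), THF, 0 °C to rt
Reagents that add atoms: none
Why: Acetic acid-buffered fluoride desilylation should remove the three aryl silyl ethers and the alkyl silyl ether without the base-induced ring opening of the flavanone that would epimerise C2.

**Compound list**

1 | (R)-4-methyldihydrofuran-2(3H)-one | O=C1C[C@@H](C)CO1 | starting material
2 | potassium (R)-4-hydroxy-3-methylbutanoate (formed in the flask) | [K+].[O-]C(=O)C[C@@H](C)CO | intermediate
3 | tert-butyldiphenylsilyl (R)-4-[(tert-butyldiphenylsilyl)oxy]-3-methylbutanoate (formed in the flask) | CC(C)(C)[Si](c1ccccc1)(c1ccccc1)OC(=O)C[C@@H](C)CO[Si](c1ccccc1)(c1ccccc1)C(C)(C)C | intermediate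
4 | (R)-4-[(tert-butyldiphenylsilyl)oxy]-3-methylbutanoic acid | OC(=O)C[C@@H](C)CO[Si](c1ccccc1)(c1ccccc1)C(C)(C)C | intermediate
5 | (S)-4-benzyloxazolidin-2-one | O=C1N[C@@H](Cc2ccccc2)CO1 | starting material
6 | (R)-4-[(tert-butyldiphenylsilyl)oxy]-3-methylbutanoic pivalic anhydride (formed in the flask) | CC(C)(C)C(=O)OC(=O)C[C@@H](C)CO[Si](c1ccccc1)(c1ccccc1)C(C)(C)C | intermediate
7 | lithium (S)-4-benzyl-2-oxooxazolidin-3-ide (formed in the flask) | [Li+].O=C1[N-][C@@H](Cc2ccccc2)CO1 | intermediate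
8 | (S)-4-benzyl-3-[(R)-4-[(tert-butyldiphenylsilyl)oxy]-3-methylbutanoyl]oxazolidin-2-one | O=C1OC[C@H](Cc2ccccc2)N1C(=O)C[C@@H](C)CO[Si](c1ccccc1)(c1ccccc1)C(C)(C)C | intermediate
9 | sodium (Z)-enolate of 8 (formed in the flask) | O=C1OC[C@H](Cc2ccccc2)N1/C([O-])=C/[C@@H](C)CO[Si](c1ccccc1)(c1ccccc1)C(C)(C)C.[Na+] | intermediate
10 | (S)-4-benzyl-3-[(2S,3R)-4-[(tert-butyldiphenylsilyl)oxy]-3-methyl-2-(3-methylbut-2-en-1-yl)butanoyl]oxazolidin-2-one | O=C1OC[C@H](Cc2ccccc2)N1C(=O)[C@@H](CC=C(C)C)[C@@H](C)CO[Si](c1ccccc1)(c1ccccc1)C(C)(C)C | intermediate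
11 | (2S,3R)-4-[(tert-butyldiphenylsilyl)oxy]-3-methyl-2-(3-methylbut-2-en-1-yl)butan-1-ol | OC[C@@H](CC=C(C)C)[C@@H](C)CO[Si](c1ccccc1)(c1ccccc1)C(C)(C)C | intermediate
12 | tert-butyl{[(2R,3S)-3-(iodomethyl)-2,6-dimethylhept-5-en-1-yl]oxy}diphenylsilane | IC[C@@H](CC=C(C)C)[C@@H](C)CO[Si](c1ccccc1)(c1ccccc1)C(C)(C)C | intermediate
13 | 2,4,6-trihydroxybenzaldehyde | O=Cc1c(O)cc(O)cc1O | starting material
14 | 2,4-bis[(tert-butyldimethylsilyl)oxy]-6-hydroxybenzaldehyde | O=Cc1c(O)cc(O[Si](C)(C)C(C)(C)C)cc1O[Si](C)(C)C(C)(C)C | intermediate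
15 | 4,6-bis[(tert-butyldimethylsilyl)oxy]-2-hydroxy-3-iodobenzaldehyde | O=Cc1c(O)c(I)c(O[Si](C)(C)C(C)(C)C)cc1O[Si](C)(C)C(C)(C)C | intermediate
16 | {(2S,3R)-4-[(tert-butyldiphenylsilyl)oxy]-3-methyl-2-(3-methylbut-2-en-1-yl)butyl}zinc iodide (formed in the flask) | I[Zn]C[C@@H](CC=C(C)C)[C@@H](C)CO[Si](c1ccccc1)(c1ccccc1)C(C)(C)C | intermediate
17 | 4,6-bis[(tert-butyldimethylsilyl)oxy]-3-[(2R,3R)-4-[(tert-butyldiphenylsilyl)oxy]-3-methyl-2-(3-methylbut-2-en-1-yl)butyl]-2-hydroxybenzaldehyde | O=Cc1c(O)c(C[C@@H](CC=C(C)C)[C@@H](C)CO[Si](c2ccccc2)(c2ccccc2)C(C)(C)C)c(O[Si](C)(C)C(C)(C)C)cc1O[Si](C)(C)C(C)(C)C | intermediate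
18 | 4-hydroxy-2-methoxybenzaldehyde | COc1cc(O)ccc1C=O | starting material
19 | 4-[(tert-butyldimethylsilyl)oxy]-2-methoxybenzaldehyde | COc1cc(O[Si](C)(C)C(C)(C)C)ccc1C=O | intermediate
20 | tert-butyl(4-ethenyl-3-methoxyphenoxy)dimethylsilane | COc1cc(O[Si](C)(C)C(C)(C)C)ccc1C=C | intermediate
21 | 3,5-bis[(tert-butyldimethylsilyl)oxy]-2-[(2R,3R)-4-[(tert-butyldiphenylsilyl)oxy]-3-methyl-2-(3-methylbut-2-en-1-yl)butyl]-6-(dimethoxymethyl)phenol (formed in the flask) | COC(OC)c1c(O)c(C[C@@H](CC=C(C)C)[C@@H](C)CO[Si](c2ccccc2)(c2ccccc2)C(C)(C)C)c(O[Si](C)(C)C(C)(C)C)cc1O[Si](C)(C)C(C)(C)C | intermediate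
22 | O-methyl oxocarbenium ion of 17 (protonated 4-methoxy ortho-quinone methide, ion-paired with the catalyst anion; formed in the flask) | C[O+]=Cc1c(O)c(C[C@@H](CC=C(C)C)[C@@H](C)CO[Si](c2ccccc2)(c2ccccc2)C(C)(C)C)c(O[Si](C)(C)C(C)(C)C)cc1O[Si](C)(C)C(C)(C)C | intermediate
23 | (2S,4S)-5,7-bis[(tert-butyldimethylsilyl)oxy]-2-{4-[(tert-butyldimethylsilyl)oxy]-2-methoxyphenyl}-8-[(2R,3R)-4-[(tert-butyldiphenylsilyl)oxy]-3-methyl-2-(3-methylbut-2-en-1-yl)butyl]-4-methoxychromane | COc1cc(O[Si](C)(C)C(C)(C)C)ccc1[C@@H]1C[C@H](OC)c2c(O[Si](C)(C)C(C)(C)C)cc(O[Si](C)(C)C(C)(C)C)c(C[C@@H](CC=C(C)C)[C@@H](C)CO[Si](c3ccccc3)(c3ccccc3)C(C)(C)C)c2O1 | intermediate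
24 | (2S)-5,7-bis[(tert-butyldimethylsilyl)oxy]-2-{4-[(tert-butyldimethylsilyl)oxy]-2-methoxyphenyl}-8-[(2R,3R)-4-[(tert-butyldiphenylsilyl)oxy]-3-methyl-2-(3-methylbut-2-en-1-yl)butyl]chroman-4-one | COc1cc(O[Si](C)(C)C(C)(C)C)ccc1[C@@H]1CC(=O)c2c(O[Si](C)(C)C(C)(C)C)cc(O[Si](C)(C)C(C)(C)C)c(C[C@@H](CC=C(C)C)[C@@H](C)CO[Si](c3ccccc3)(c3ccccc3)C(C)(C)C)c2O1 | intermediate
25 | (2S)-5,7-dihydroxy-2-(4-hydroxy-2-methoxyphenyl)-8-[(2R,3R)-4-hydroxy-3-methyl-2-(3-methylbut-2-en-1-yl)butyl]chroman-4-one | COc1cc(O)ccc1[C@@H]1CC(=O)c2c(O)cc(O)c(C[C@@H](CC=C(C)C)[C@@H](C)CO)c2O1 | target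

**Total step count:** 13.
**Longest linear sequence:** 9 steps (steps 1, 2, 3, 4, 5, 8, 11, 12, 13).

**Steps most likely to fail**

1. Step 11 (proposed new method). The ion pair may give poor facial selectivity at C2, or the acid may oligomerise the electron-rich styrene before it is trapped. The fallback uses known chemistry, sets out from 17 and 19 and comes back to the route at 24. Aldehyde 19 is homologated with lithiated trimethylsilyldiazomethane (Me3SiCHN2, LiN(i-Pr)2, THF, −78 °C to rt, Colvin rearrangement) to tert-butyl(4-ethynyl-3-methoxyphenoxy)dimethylsilane F1. Its lithium acetylide (n-BuLi, 2.2 equiv, THF, −78 °C) is added to 17 to give the propargylic alcohol 1-{4,6-bis[(tert-butyldimethylsilyl)oxy]-2-hydroxy-3-alkylphenyl}-3-aryl-prop-2-yn-1-ol F2 (both carbinol epimers). MnO2 oxidation gives the 2-hydroxyaryl ynone F3, which is cyclised 6-endo with catalytic 4-(dimethylamino)pyridine in DMF to the silyl-protected flavone F4. Copper hydride-catalysed asymmetric conjugate reduction of the chromone double bond (Cu(OAc)2, DTBM-SEGPHOS antipode chosen for 2S, (EtO)2MeSiH, t-BuOH, toluene) then gives 24.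

2. Step 8. Oxidative addition into the hindered, electron-rich iodophenol may be slow, so that protonolysis of the alkylzinc by the free phenol or β-hydride elimination takes over. The fallback sets out from 12 and 15 and comes back at 17. Iodide 12 is lithiated (t-BuLi, Et2O, −78 °C) and trapped with B-methoxy-9-borabicyclo[3.3.1]nonane to give the lithium alkyl(methoxy)borate F5, which is coupled with 15 in a B-alkyl Suzuki–Miyaura reaction (PdCl2(dppf), K3PO4, THF/DMF, rt) to give 17.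

3. Step 12. Hydride abstraction by DDQ may also occur at C2 (over-oxidation towards flavene-type products) or the alkyl silyl ether may be lost. The fallback sets out from 23 and comes back at 24. The benzylic methyl ether is solvolysed (pyridinium p-toluenesulfonate, acetone/H2O, rt) to the flavan-4-ol F6 (both C4 epimers), which is oxidised with Dess–Martin periodinane (NaHCO3, CH2Cl2) to 24.

**Further compounds**

F1 | step 11 | tert-butyl(4-ethynyl-3-methoxyphenoxy)dimethylsilane | COc1cc(O[Si](C)(C)C(C)(C)C)ccc1C#C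
F2 | step 11 | 1-{4,6-bis[(tert-butyldimethylsilyl)oxy]-3-[(2R,3R)-4-[(tert-butyldiphenylsilyl)oxy]-3-methyl-2-(3-methylbut-2-en-1-yl)butyl]-2-hydroxyphenyl}-3-{4-[(tert-butyldimethylsilyl)oxy]-2-methoxyphenyl}prop-2-yn-1-ol (both carbinol epimers) | COc1cc(O[Si](C)(C)C(C)(C)C)ccc1C#CC(O)c1c(O)c(C[C@@H](CC=C(C)C)[C@@H](C)CO[Si](c2ccccc2)(c2ccccc2)C(C)(C)C)c(O[Si](C)(C)C(C)(C)C)cc1O[Si](C)(C)C(C)(C)C
F3 | step 11 | 1-{4,6-bis[(tert-butyldimethylsilyl)oxy]-3-[(2R,3R)-4-[(tert-butyldiphenylsilyl)oxy]-3-methyl-2-(3-methylbut-2-en-1-yl)butyl]-2-hydroxyphenyl}-3-{4-[(tert-butyldimethylsilyl)oxy]-2-methoxyphenyl}prop-2-yn-1-one | COc1cc(O[Si](C)(C)C(C)(C)C)ccc1C#CC(=O)c1c(O)c(C[C@@H](CC=C(C)C)[C@@H](C)CO[Si](c2ccccc2)(c2ccccc2)C(C)(C)C)c(O[Si](C)(C)C(C)(C)C)cc1O[Si](C)(C)C(C)(C)C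
F4 | step 11 | 5,7-bis[(tert-butyldimethylsilyl)oxy]-2-{4-[(tert-butyldimethylsilyl)oxy]-2-methoxyphenyl}-8-[(2R,3R)-4-[(tert-butyldiphenylsilyl)oxy]-3-methyl-2-(3-methylbut-2-en-1-yl)butyl]-4H-chromen-4-one | COc1cc(O[Si](C)(C)C(C)(C)C)ccc1-c1cc(=O)c2c(O[Si](C)(C)C(C)(C)C)cc(O[Si](C)(C)C(C)(C)C)c(C[C@@H](CC=C(C)C)[C@@H](C)CO[Si](c3ccccc3)(c3ccccc3)C(C)(C)C)c2o1
F5 | step 8 | lithium {(2S,3R)-4-[(tert-butyldiphenylsilyl)oxy]-3-methyl-2-(3-methylbut-2-en-1-yl)butyl}(methoxy)-9-borabicyclo[3.3.1]nonan-9-uide | [Li+].CO[B-]1(C[C@@H](CC=C(C)C)[C@@H](C)CO[Si](c2ccccc2)(c2ccccc2)C(C)(C)C)C2CCCC1CCC2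
F6 | step 12 | (2S)-5,7-bis[(tert-butyldimethylsilyl)oxy]-2-{4-[(tert-butyldimethylsilyl)oxy]-2-methoxyphenyl}-8-[(2R,3R)-4-[(tert-butyldiphenylsilyl)oxy]-3-methyl-2-(3-methylbut-2-en-1-yl)butyl]chroman-4-ol (both C4 epimers) | COc1cc(O[Si](C)(C)C(C)(C)C)ccc1[C@@H]1CC(O)c2c(O[Si](C)(C)C(C)(C)C)cc(O[Si](C)(C)C(C)(C)C)c(C[C@@H](CC=C(C)C)[C@@H](C)CO[Si](c3ccccc3)(c3ccccc3)C(C)(C)C)c2O1
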